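## Retrosynthetic overview
1. Target 10 ⇒ diprenyl flavanone 8. The tertiary C–O bond and the E-styrenyl alkene come from a sensitised singlet-oxygen ene reaction on one of two equivalent prenyl groups.
2. 8 ⇒ (2S)-3′,5′-diiodoisosakuranetin 6 + prenyl acetate 7. Both aryl–prenyl C–C bonds form in one Ni-catalysed electroreductive coupling.
3. 6 ⇒ (2S)-naringin 1. The sugar masks 7-OH, so only 4′-OH is methylated; ring B is iodinated at the phenol stage, and ring-A iodides are erased during deglycosylation.
4. No ring is built. Rings A, C and B and the C2 stereocentre are bought together in 1, and C2 is never a reacting centre.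

Assumption: naringin is used as the pure (2S)-epimer. The 2S and 2R forms are diastereomers because of the sugar, so commercial material is recrystallised from water and checked by ordinary HPLC.

## Route

**Step 1**
Reactants: 1 (2S)-naringin; 2 N-iodosuccinimide
Product: 3 (2S)-3′,5′,6,8-tetraiodonaringin
Conditions: NIS (4.6 equiv), TsOH·H2O (0.2 equiv), MeCN–MeOH 1:1, 0 °C → rt, dark
Reagents that add atoms: N-iodosuccinimide, O=C1CCC(=O)N1I
Why: Electrophilic aromatic iodination is driven to exhaustion at every activated C–H (3′,5′ ortho to the free 4′-OH; 6,8 on the phloroglucinol ring), which sidesteps the unfavourable ring A versus ring B selectivity; incomplete ring-A iodination does not matter because step 3 converges, and the mildly acidic medium leaves the glycosidic bonds and the bought C2 centre untouched.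

**Step 2**
Reactants: 3 tetraiodonaringin; 4 iodomethane
Product: 5 (2S)-3′,5′,6,8-tetraiodo-4′-O-methylnaringin (tetraiodoponcirin)
Conditions: MeI (3 equiv), KHCO3 (2 equiv), DMF, 30 °C
Reagents that add atoms: iodomethane, CI
Why: Williamson O-methylation is selective because the 2,6-diiodophenol (pKa about 6.5) is the only OH ionised by bicarbonate, 7-O is blocked by the sugar and the chelated 5-OH and sugar alcohols are inert; the weak base avoids retro-oxa-Michael epimerisation at C2, and any 2R material would appear as a separable diastereomer.

**Step 3**
Reactants: 5 tetraiodoponcirin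
Product: 6 (2S)-2-(3,5-diiodo-4-methoxyphenyl)-5,7-dihydroxychroman-4-one (3′,5′-diiodoisosakuranetin)
Conditions: 1.5 M H2SO4, NaHSO3 (8 equiv), NaI (cat.), EtOH–H2O 1:1, 85 °C, sealed vessel
Reagents that add atoms: none
Why: Acid-catalysed glycoside hydrolysis frees 7-OH while the same medium protodeiodinates ring A only, because only the phloroglucinol ring is basic enough for ipso-protonation (I+ is removed by I−/bisulfite) and the twisted 2,6-diiodoanisole ring B is inert; there is no base, and the electron-poor B ring disfavours benzylic C2–O ionisation, so C2 is retained (ee checked by HPLC, product recrystallised).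

**Step 4**
Reactants: 6 3′,5′-diiodoisosakuranetin; 7 prenyl acetate (3-methylbut-2-en-1-yl acetate)
Product: 8 (2S)-5,7-dihydroxy-2-[4-methoxy-3,5-bis(3-methylbut-2-en-1-yl)phenyl]chroman-4-one
Conditions: NiBr2·dme (15 mol %), 2,2′-bipyridine (18 mol %), 7 (6 equiv), Bu4NBF4, DMF, undivided cell, Fe(+)/Ni foam(−), constant current, about 7 F/mol, rt, Ar; dilute HCl work-up
Reagents that add atoms: prenyl acetate, CC(C)=CCOC(C)=O
Why: Proposed new method: a twofold, base-free electroreductive aryl–prenyl cross-electrophile coupling on an unprotected, epimerisable polyphenol, in which the phenolic protons are first discharged as H2, cathodic Ni(0)(bpy) (about −1.2 V vs SCE, well positive of the chelated aryl ketone) inserts into each C–I bond, the reduced aryl-Ni(I) ionises prenyl acetate to an aryl-Ni(III)(η3-prenyl) species, and reductive elimination at the unsubstituted terminus gives the linear prenylarene, while anodic Fe2+ binds acetate and phenoxide and avoids nucleophilic prenylzinc, and the anionic vinylogous-carboxylate ketone resists allylation and C3 deprotonation so C2 is preserved; the closest known reaction type is Ni-catalysed sacrificial-anode (or Zn/Mn-driven) coupling of aryl halides with allylic acetates, which has not been shown for double prenylation flanking a methoxy group or on free-phenol flavanones.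

**Step 5**
Reactants: 8 diprenyl flavanone; 9 dioxygen
Product: 10 target, (2S)-5,7-dihydroxy-2-{3-[(1E)-3-hydroxy-3-methylbut-1-en-1-yl]-4-methoxy-5-(3-methylbut-2-en-1-yl)phenyl}chroman-4-one
Conditions: O2, tetraphenylporphyrin (1 mol %), white LED (>400 nm filter), CH2Cl2, 0 °C, stopped at about 50 % conversion; then PPh3, 0 °C → rt
Reagents that add atoms: dioxygen, O=O
Why: In this Schenck ene photooxygenation only the dye absorbs, 1O2 attacks the trisubstituted alkene, and abstraction of a benzylic H puts OOH on the tertiary carbon and gives the E-alkene, with PPh3 then reducing O–O to OH; the two prenyl groups are equivalent by B-ring rotation so either one gives 10, the un-ionised acylphloroglucinol ring is not consumed by 1O2, and the secondary-alcohol regioisomer (about 1:1) and recovered 8 (recycled) are removed by chromatography under neutral conditions that leave C2 alone.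

## Compound list
| No. | Name | SMILES | Role |
|---|---|---|---|
| 1 | (2S)-naringin | `C[C@H]1[C@@H]([C@H]([C@H]([C@@H](O1)O[C@@H]2[C@H]([C@@H]([C@H](O[C@H]2Oc3cc(O)c4C(=O)C[C@H](Oc4c3)c5ccc(O)cc5)CO)O)O)O)O)O` | starting material |
| 2 | N-iodosuccinimide | `O=C1CCC(=O)N1I` | starting material (reagent) |
| 3 | (2S)-3′,5′,6,8-tetraiodonaringin | `C[C@H]1[C@@H]([C@H]([C@H]([C@@H](O1)O[C@@H]2[C@H]([C@@H]([C@H](O[C@H]2Oc3c(I)c(O)c4C(=O)C[C@H](Oc4c3I)c5cc(I)c(O)c(I)c5)CO)O)O)O)O)O` | intermediate |
| 4 | iodomethane | `CI` | starting material (reagent) |
| 5 | (2S)-3′,5′,6,8-tetraiodo-4′-O-methylnaringin | `C[C@H]1[C@@H]([C@H]([C@H]([C@@H](O1)O[C@@H]2[C@H]([C@@H]([C@H](O[C@H]2Oc3c(I)c(O)c4C(=O)C[C@H](Oc4c3I)c5cc(I)c(OC)c(I)c5)CO)O)O)O)O)O` | intermediate |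
| 6 | (2S)-3′,5′-diiodoisosakuranetin | `COc1c(I)cc(cc1I)[C@@H]2CC(=O)c3c(O)cc(O)cc3O2` | intermediate |
| 7 | prenyl acetate | `CC(C)=CCOC(C)=O` | starting material |
| 8 | (2S)-3′,5′-diprenyl-4′-O-methylnaringenin | `COc1c(CC=C(C)C)cc(cc1CC=C(C)C)[C@@H]2CC(=O)c3c(O)cc(O)cc3O2` | intermediate |
| 9 | dioxygen | `O=O` | starting material (reagent) |
| 10 | target (2S, E) | `COc1c(/C=C/C(C)(C)O)cc([C@@H]2CC(=O)c3c(O)cc(O)cc3O2)cc1CC=C(C)C` | target |

## Totals
Total steps: 5. Longest linear sequence: 5.

## Steps most likely to fail
1. **Step 4 (proposed new step).**
   - Risks: hydrodeiodination by the phenolic protons, stalling at the mono-prenyl iodide, and traces of branched isomer or carbonyl allylation.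
   - Fallback (known chemistry): a twofold Stille coupling of 6 with tributyl(3-methylbut-2-en-1-yl)stannane, Pd(PPh3)4, DMF, 80 °C. This is base-free, tolerates phenols and gives the linear product.
2. **Step 5.**
   - Risks: statistical mono versus bis oxidation and roughly 1:1 tertiary to secondary regiochemistry. I expect about 20 % isolated yield, or about 40 % based on recovered 8.
   - Fallback: drop the late oxidation.
     - Carry out a statistical mono-Heck reaction on 6 with 2-methylbut-3-en-2-ol (Pd(OAc)2, Bu4NCl, NaHCO3, DMF, 50 °C). This installs the E-hydroxyalkenyl arm with fixed regiochemistry.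
     - Then prenylate the remaining C–I bond. The step count is unchanged.
3. **Step 3.**
   - Risks: incomplete removal of the C8 iodide, or some loss of ee in hot acid.
   - Fallback: never halogenate ring A.
     - Methylate and hydrolyse naringin first to give (2S)-isosakuranetin.
     - Functionalise ring B by sterically governed Ir-catalysed C–H borylation. Both ring-A C–H bonds sit between two oxygen substituents and are inert to it.
     - Finish with Cu-mediated iododeboronation, in two passes if needed, to reach 6.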